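**Retrosynthetic overview**
- The quinone comes from oxidative demethylation of a p-methoxyphenol that already carries the all-E hexaprenyl chain; that phenol comes from reductive removal of a benzylic/allylic phenylsulfonyl group.
- Key C–C bond (ring carbon to chain C1): Michael addition of lithiated all-E hexaprenyl phenyl sulfone to the quinone monoketal 4,4,5-trimethoxy-2-methylcyclohexa-2,5-dien-1-one, then loss of MeOH to re-aromatise. The monoketal has only one free enone β-carbon, so the position of the chain is fixed.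
- The monoketal comes from 3,4-dimethoxytoluene by formylation, Dakin oxidation and PhI(OAc)2/MeOH.
- The hexaprenyl sulfone comes from hexaprenol, built from two (2E,6E)-farnesol halves by sulfone alkylation; four E-olefins are bought in farnesol and the fifth is set by E-selective SeO2 oxidation.
- Rings: the single six-membered carbocycle is bought as an arene; no ring is formed. It is dearomatised to the monoketal, re-aromatised after the Michael step, and oxidised to the quinone last.

Assumption: the target has no stereocentre, so "single enantiomer" is read as the single (2E,6E,10E,14E,18E) geometric isomer. Reagents and solvents are not numbered; starting materials, intermediates and products are.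

**Route**

Step 1
Reactants: 1 (2E,6E)-farnesol
Product: 2 (2E,6E)-farnesyl bromide
Conditions: PBr3 (0.4 equiv), Et2O, −10 to 0 °C, used crude
Reagents that add atoms: phosphorus tribromide, BrP(Br)Br
Why: Bromination of a primary allylic alcohol through its phosphite ester (SN2) at low temperature proceeds without allylic transposition and keeps both E-olefins.

Step 2
Reactants: 2 (2E,6E)-farnesyl bromide
Product: 3 (2E,6E)-farnesyl phenyl sulfone
Conditions: PhSO2Na, DMF, rt
Reagents that add atoms: sodium benzenesulfinate, [Na+].[O-]S(=O)c1ccccc1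
Why: SN2 S-alkylation of the sulfinate by the primary allylic bromide gives the primary sulfone with unchanged olefin geometry.

Step 3
Reactants: 1 (2E,6E)-farnesol
Product: 4 (2E,6E)-farnesyl tert-butyldiphenylsilyl ether
Conditions: TBDPSCl, imidazole, DMF, rt
Reagents that add atoms: tert-butyl(chloro)diphenylsilane, CC(C)(C)[Si](Cl)(c1ccccc1)c1ccccc1
Why: Silylation of the primary alcohol gives an ether that survives the later oxidation, bromination, carbanion and hydride steps.

Step 4
Reactants: 4 (2E,6E)-farnesyl tert-butyldiphenylsilyl ether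
Product: 5 (2E,6E,10E)-12-[(tert-butyldiphenylsilyl)oxy]-2,6,10-trimethyldodeca-2,6,10-trien-1-ol
Conditions: SeO2 (0.1 equiv), t-BuOOH (2 equiv), salicylic acid (0.1 equiv), CH2Cl2, 0 °C to rt, stopped at partial conversion, chromatography
Reagents that add atoms: tert-butyl hydroperoxide, CC(C)(C)OO
Why: Catalytic SeO2 allylic oxidation (ene reaction then [2,3]-sigmatropic shift) attacks the terminal, most electron-rich trisubstituted olefin at its (E)-methyl group, so the new 10E allylic alcohol geometry is set by the mechanism.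

Step 5
Reactants: 5 (2E,6E,10E)-12-[(tert-butyldiphenylsilyl)oxy]-2,6,10-trimethyldodeca-2,6,10-trien-1-ol
Product: 6 (2E,6E,10E)-12-bromo-3,7,11-trimethyldodeca-2,6,10-trien-1-yl tert-butyldiphenylsilyl ether
Conditions: CBr4, PPh3, CH2Cl2, 0 °C
Reagents that add atoms: carbon tetrabromide, BrC(Br)(Br)Br
Why: The Appel reaction converts the primary allylic alcohol to the bromide by SN2 under neutral conditions that leave the silyl ether and the E-olefins untouched.

Step 6
Reactants: 3 (2E,6E)-farnesyl phenyl sulfone; 6 (2E,6E,10E)-12-bromo-3,7,11-trimethyldodeca-2,6,10-trien-1-yl tert-butyldiphenylsilyl ether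
Product: 8 tert-butyl{[(2E,6E,10E,14E,18E)-3,7,11,15,19,23-hexamethyl-13-(phenylsulfonyl)tetracosa-2,6,10,14,18,22-hexaen-1-yl]oxy}diphenylsilane (racemic at C13), via lithiated farnesyl phenyl sulfone 7 (not isolated)
Conditions: 3, n-BuLi, THF, −78 °C; then 6, −78 to −20 °C
Reagents that add atoms: none
Why: Alkylation of the α-sulfonyl allyl carbanion (Julia/Biellmann-type sulfone coupling) takes place at the α-carbon with the primary allylic bromide by SN2, joining the two C15 halves without touching any olefin.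

Step 7
Reactants: 8 tert-butyl{[(2E,6E,10E,14E,18E)-3,7,11,15,19,23-hexamethyl-13-(phenylsulfonyl)tetracosa-2,6,10,14,18,22-hexaen-1-yl]oxy}diphenylsilane
Product: 9 all-E hexaprenyl tert-butyldiphenylsilyl ether
Conditions: PdCl2(dppp) (5 mol %), LiBHEt3 (2.5 equiv), THF, 0 °C
Reagents that add atoms: none
Why: Zerovalent palladium ionises the allylic sulfone to a π-allyl complex and hydride is delivered to the less substituted terminus (Tsuji–Trost-type reductive desulfonylation), which keeps the double bond in place and E; the allylic silyl ether does not ionise.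

Step 8
Reactants: 9 all-E hexaprenyl tert-butyldiphenylsilyl ether
Product: 10 (2E,6E,10E,14E,18E)-hexaprenol
Conditions: Bu4NF, THF, rt
Reagents that add atoms: none
Why: Fluoride-induced desilylation is driven by the strong Si–F bond and does not affect the polyene.

Step 9
Reactants: 10 (2E,6E,10E,14E,18E)-hexaprenol
Product: 11 (2E,6E,10E,14E,18E)-hexaprenyl bromide
Conditions: PBr3 (0.4 equiv), Et2O, −10 °C, dark, used crude
Reagents that add atoms: phosphorus tribromide, BrP(Br)Br
Why: Low-temperature PBr3 bromination of the primary allylic alcohol (SN2 on the phosphite ester) is the standard polyprenol-to-bromide conversion and retains the 2E geometry.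

Step 10
Reactants: 11 (2E,6E,10E,14E,18E)-hexaprenyl bromide
Product: 12 (2E,6E,10E,14E,18E)-hexaprenyl phenyl sulfone
Conditions: PhSO2Na, DMF, rt
Reagents that add atoms: sodium benzenesulfinate, [Na+].[O-]S(=O)c1ccccc1
Why: SN2 S-alkylation of the sulfinate gives the primary allylic sulfone that serves as the Michael donor.

Step 11
Reactants: 13 3,4-dimethoxytoluene
Product: 14 4,5-dimethoxy-2-methylbenzaldehyde
Conditions: Cl2CHOMe, TiCl4, CH2Cl2, 0 °C; then ice-water
Reagents that add atoms: dichloromethyl methyl ether, COC(Cl)Cl; water, O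
Why: Rieche formylation (electrophilic aromatic substitution) takes place at the position para to one methoxy group and ortho to the methyl group, the most activated and least hindered site.

Step 12
Reactants: 14 4,5-dimethoxy-2-methylbenzaldehyde
Product: 16 4,5-dimethoxy-2-methylphenol, via aryl formate 15 (not isolated)
Conditions: mCPBA, CH2Cl2, rt; aq. NaHCO3 wash; then K2CO3 (cat.), MeOH, rt
Reagents that add atoms: 3-chloroperoxybenzoic acid, OOC(=O)c1cccc(Cl)c1
Why: Baeyer–Villiger (Dakin-type) oxidation of the electron-rich benzaldehyde migrates the aryl group to oxygen, and methanolysis of the formate frees the phenol.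

Step 13
Reactants: 16 4,5-dimethoxy-2-methylphenol
Product: 17 4,4,5-trimethoxy-2-methylcyclohexa-2,5-dien-1-one
Conditions: PhI(OAc)2, MeOH, 0 °C; NaHCO3 work-up, stored over a trace of Et3N
Reagents that add atoms: methanol, CO
Why: Hypervalent-iodine oxidative dearomatisation of a p-methoxyphenol is trapped by methanol at the para carbon, giving the p-quinone monoketal whose ketal sits next to the methoxy-bearing carbon.

Step 14
Reactants: 12 (2E,6E,10E,14E,18E)-hexaprenyl phenyl sulfone; 17 4,4,5-trimethoxy-2-methylcyclohexa-2,5-dien-1-one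
Product: 21 4,5-dimethoxy-2-methyl-3-[(2E,6E,10E,14E,18E)-3,7,11,15,19,23-hexamethyl-1-(phenylsulfonyl)tetracosa-2,6,10,14,18,22-hexaen-1-yl]phenol (racemic), via lithiated hexaprenyl phenyl sulfone 18 (not isolated), via lithium enolate Michael adduct 19 (not isolated), via ketone Michael adduct 20 (not isolated)
Conditions: 12, n-BuLi, THF, −78 °C; DMPU; then 17, −78 to −20 °C; AcOH; then TsOH·H2O (5 mol %), CH2Cl2, 0 °C to rt
Reagents that add atoms: none
Why: In this Michael addition the soft α-sulfonyl allyl carbanion adds through its unsubstituted α-carbon to the only free enone β-carbon of the monoketal (the other β-carbon is a deactivated vinylogous-ester carbon and 1,2-addition to the hindered carbonyl is reversible), and acid-induced loss of MeOH re-aromatises the adduct with the chain fixed between the methyl- and methoxy-bearing carbons; the sulfonyl-bearing stereocentre is racemic and is erased in step 15.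

Step 15
Reactants: 21 4,5-dimethoxy-2-methyl-3-[(2E,6E,10E,14E,18E)-3,7,11,15,19,23-hexamethyl-1-(phenylsulfonyl)tetracosa-2,6,10,14,18,22-hexaen-1-yl]phenol
Product: 22 4,5-dimethoxy-2-methyl-3-[(2E,6E,10E,14E,18E)-3,7,11,15,19,23-hexamethyltetracosa-2,6,10,14,18,22-hexaen-1-yl]phenol
Conditions: PdCl2(dppp) (5 mol %), LiBHEt3 (4 equiv), THF, 0 °C
Reagents that add atoms: none
Why: Zerovalent palladium ionises the benzylic/allylic sulfone to a π-allyl complex and hydride goes to the less substituted (benzylic) terminus (Tsuji–Trost-type reductive desulfonylation), leaving the 2E trisubstituted olefin in place; the phenol is carried as its lithium phenoxide.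

Step 16
Reactants: 22 4,5-dimethoxy-2-methyl-3-[(2E,6E,10E,14E,18E)-3,7,11,15,19,23-hexamethyltetracosa-2,6,10,14,18,22-hexaen-1-yl]phenol
Product: 23 2-methoxy-5-methyl-6-[(2E,6E,10E,14E,18E)-3,7,11,15,19,23-hexamethyltetracosa-2,6,10,14,18,22-hexaen-1-yl]cyclohexa-2,5-diene-1,4-dione (target)
Conditions: PhI(OAc)2, MeCN/H2O (2:1), 0 °C
Reagents that add atoms: water, O
Why: Hypervalent-iodine oxidation of the p-methoxyphenol lets water add at the para carbon and expel MeOH to give the 1,4-quinone (oxidative demethylation), while the isolated trisubstituted olefins are inert.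

**Compound list**

1 | (2E,6E)-farnesol | OC/C=C(\C)CC/C=C(\C)CCC=C(C)C | starting material
2 | (2E,6E)-farnesyl bromide | BrC/C=C(\C)CC/C=C(\C)CCC=C(C)C | intermediate
3 | (2E,6E)-farnesyl phenyl sulfone | O=S(=O)(C/C=C(\C)CC/C=C(\C)CCC=C(C)C)c1ccccc1 | intermediate
4 | (2E,6E)-farnesyl tert-butyldiphenylsilyl ether | CC(C)(C)[Si](c1ccccc1)(c1ccccc1)OC/C=C(\C)CC/C=C(\C)CCC=C(C)C | intermediate
5 | (2E,6E,10E)-12-[(tert-butyldiphenylsilyl)oxy]-2,6,10-trimethyldodeca-2,6,10-trien-1-ol | CC(C)(C)[Si](c1ccccc1)(c1ccccc1)OC/C=C(\C)CC/C=C(\C)CC/C=C(\C)CO | intermediate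
6 | (2E,6E,10E)-12-bromo-3,7,11-trimethyldodeca-2,6,10-trien-1-yl tert-butyldiphenylsilyl ether | CC(C)(C)[Si](c1ccccc1)(c1ccccc1)OC/C=C(\C)CC/C=C(\C)CC/C=C(\C)CBr | intermediate
7 | lithiated farnesyl phenyl sulfone (α-lithio, not isolated) | [Li]C(/C=C(\C)CC/C=C(\C)CCC=C(C)C)S(=O)(=O)c1ccccc1 | intermediate
8 | tert-butyl{[(2E,6E,10E,14E,18E)-3,7,11,15,19,23-hexamethyl-13-(phenylsulfonyl)tetracosa-2,6,10,14,18,22-hexaen-1-yl]oxy}diphenylsilane (racemic at C13) | CC(C)(C)[Si](c1ccccc1)(c1ccccc1)OC/C=C(\C)CC/C=C(\C)CC/C=C(\C)CC(/C=C(\C)CC/C=C(\C)CCC=C(C)C)S(=O)(=O)c1ccccc1 | intermediate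
9 | all-E hexaprenyl tert-butyldiphenylsilyl ether | CC(C)(C)[Si](c1ccccc1)(c1ccccc1)OC/C=C(\C)CC/C=C(\C)CC/C=C(\C)CC/C=C(\C)CC/C=C(\C)CCC=C(C)C | intermediate
10 | (2E,6E,10E,14E,18E)-3,7,11,15,19,23-hexamethyltetracosa-2,6,10,14,18,22-hexaen-1-ol (hexaprenol) | OC/C=C(\C)CC/C=C(\C)CC/C=C(\C)CC/C=C(\C)CC/C=C(\C)CCC=C(C)C | intermediate
11 | all-E hexaprenyl bromide | BrC/C=C(\C)CC/C=C(\C)CC/C=C(\C)CC/C=C(\C)CC/C=C(\C)CCC=C(C)C | intermediate
12 | all-E hexaprenyl phenyl sulfone | O=S(=O)(C/C=C(\C)CC/C=C(\C)CC/C=C(\C)CC/C=C(\C)CC/C=C(\C)CCC=C(C)C)c1ccccc1 | intermediate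
13 | 3,4-dimethoxytoluene (1,2-dimethoxy-4-methylbenzene) | COc1ccc(C)cc1OC | starting material
14 | 4,5-dimethoxy-2-methylbenzaldehyde | COc1cc(C)c(C=O)cc1OC | intermediate
15 | 4,5-dimethoxy-2-methylphenyl formate (not isolated) | COc1cc(C)c(OC=O)cc1OC | intermediate
16 | 4,5-dimethoxy-2-methylphenol | COc1cc(C)c(O)cc1OC | intermediate
17 | 4,4,5-trimethoxy-2-methylcyclohexa-2,5-dien-1-one | COC1=CC(=O)C(C)=CC1(OC)OC | intermediate
18 | lithiated hexaprenyl phenyl sulfone (α-lithio, not isolated) | [Li]C(/C=C(\C)CC/C=C(\C)CC/C=C(\C)CC/C=C(\C)CC/C=C(\C)CCC=C(C)C)S(=O)(=O)c1ccccc1 | intermediate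
19 | lithium enolate of the Michael adduct (diastereomer mixture, not isolated) | [Li]OC1=C(C)C(C(/C=C(\C)CC/C=C(\C)CC/C=C(\C)CC/C=C(\C)CC/C=C(\C)CCC=C(C)C)S(=O)(=O)c2ccccc2)C(OC)(OC)C(OC)=C1 | intermediate
20 | 3,4,4-trimethoxy-6-methyl-5-[1-(phenylsulfonyl)-all-E-hexaprenyl]cyclohex-2-en-1-one (diastereomer mixture, not isolated) | COC1=CC(=O)C(C)C(C(/C=C(\C)CC/C=C(\C)CC/C=C(\C)CC/C=C(\C)CC/C=C(\C)CCC=C(C)C)S(=O)(=O)c2ccccc2)C1(OC)OC | intermediate
21 | 4,5-dimethoxy-2-methyl-3-[(2E,6E,10E,14E,18E)-3,7,11,15,19,23-hexamethyl-1-(phenylsulfonyl)tetracosa-2,6,10,14,18,22-hexaen-1-yl]phenol (racemic) | COc1cc(O)c(C)c(C(/C=C(\C)CC/C=C(\C)CC/C=C(\C)CC/C=C(\C)CC/C=C(\C)CCC=C(C)C)S(=O)(=O)c2ccccc2)c1OC | intermediate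
22 | 4,5-dimethoxy-2-methyl-3-[(2E,6E,10E,14E,18E)-3,7,11,15,19,23-hexamethyltetracosa-2,6,10,14,18,22-hexaen-1-yl]phenol | COc1cc(O)c(C)c(C/C=C(\C)CC/C=C(\C)CC/C=C(\C)CC/C=C(\C)CC/C=C(\C)CCC=C(C)C)c1OC | intermediate
23 | 2-methoxy-5-methyl-6-[(2E,6E,10E,14E,18E)-3,7,11,15,19,23-hexamethyltetracosa-2,6,10,14,18,22-hexaen-1-yl]cyclohexa-2,5-diene-1,4-dione (CHEBI:28711) | COC1=CC(=O)C(C)=C(C/C=C(\C)CC/C=C(\C)CC/C=C(\C)CC/C=C(\C)CC/C=C(\C)CCC=C(C)C)C1=O | target

**Totals**
Total step count: 16.
Longest linear sequence: 11 steps (1 → 4 → 5 → 6 → 8 → 9 → 10 → 11 → 12 → 21 → 22 → 23; steps 3–10 and 14–16).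

**Three steps most likely to fail, with fallbacks**

Step 14 (Michael union). Risks are competing 1,2-addition, slow attack at a β-carbon flanked by the methyl group and the ketal, and proton transfer. The fallback sets out from 11 and 17 and comes back to the route at 23. Hydrolyse 17 with aqueous oxalic acid in THF to 2-methoxy-5-methyl-1,4-benzoquinone F1. Treat 11 with Bu3SnLi in THF at −78 °C to give tributyl[(2E,6E,10E,14E,18E)-hexaprenyl]stannane F2. Combine F1 and F2 with BF3·OEt2 in CH2Cl2 at −78 °C; this is a Lewis-acid-promoted allylation of the quinone carbonyl followed by allyl shift and gives 3-[(all-E)-hexaprenyl]-5-methoxy-2-methylbenzene-1,4-diol F3. The regioisomer prenylated next to the methoxy group must be removed by chromatography, because this route does not fix the position. Oxidise F3 with Ag2O in Et2O to 23, bypassing 21 and 22.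

Step 15 (desulfonylation next to the arene). Hydride could be delivered to the far allyl terminus, giving a styrene-type isomer, or the 2E olefin could scramble. The fallback sets out from 21 and comes back at 22. Silylate the phenol (TBSCl, imidazole, DMF) to tert-butyl{4,5-dimethoxy-2-methyl-3-[1-(phenylsulfonyl)-all-E-hexaprenyl]phenoxy}dimethylsilane F4. Cleave the C–S bond by electron transfer with Na/Hg (6% Na), Na2HPO4, MeOH–THF, −20 °C; this is a radical-anion fragmentation with no π-allyl palladium intermediate and gives tert-butyl{4,5-dimethoxy-2-methyl-3-[(all-E)-hexaprenyl]phenoxy}dimethylsilane F5. Remove the silyl group with Bu4NF in THF to return to 22.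

Step 4 (SeO2 allylic oxidation). Risks are modest yield, over-oxidation to the enal and some oxidation at internal olefins. The fallback sets out from 4 and comes back at 5, replacing direct C–H oxidation by terminal cleavage and E-selective olefination.
- N-bromosuccinimide in THF/H2O at 0 °C gives the terminal bromohydrin (6E,10E)-3-bromo-12-[(tert-butyldiphenylsilyl)oxy]-2,6,10-trimethyldodeca-6,10-dien-2-ol F6.
- K2CO3 in MeOH closes it to the terminal epoxide tert-butyl{[(2E,6E)-9-(3,3-dimethyloxiran-2-yl)-3,7-dimethylnona-2,6-dien-1-yl]oxy}diphenylsilane F7.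
- H5IO6 in THF/Et2O cleaves the epoxide to (4E,8E)-10-[(tert-butyldiphenylsilyl)oxy]-4,8-dimethyldeca-4,8-dienal F8.
- Wittig reaction with the stabilised ylide Ph3P=C(CH3)CO2Et in CH2Cl2 gives ethyl (2E,6E,10E)-12-[(tert-butyldiphenylsilyl)oxy]-2,6,10-trimethyldodeca-2,6,10-trienoate F9.
- i-Bu2AlH in CH2Cl2 at −78 °C reduces the ester to 5.

**Further compounds**

F1 | step 14 | 2-methoxy-5-methyl-1,4-benzoquinone | COC1=CC(=O)C(C)=CC1=O
F2 | step 14 | tributyl[(2E,6E,10E,14E,18E)-hexaprenyl]stannane | CCCC[Sn](CCCC)(CCCC)C/C=C(\C)CC/C=C(\C)CC/C=C(\C)CC/C=C(\C)CC/C=C(\C)CCC=C(C)C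
F3 | step 14 | 3-[(all-E)-hexaprenyl]-5-methoxy-2-methylbenzene-1,4-diol | COc1cc(O)c(C)c(C/C=C(\C)CC/C=C(\C)CC/C=C(\C)CC/C=C(\C)CC/C=C(\C)CCC=C(C)C)c1O
F4 | step 15 | tert-butyl{4,5-dimethoxy-2-methyl-3-[1-(phenylsulfonyl)-all-E-hexaprenyl]phenoxy}dimethylsilane (racemic) | COc1cc(O[Si](C)(C)C(C)(C)C)c(C)c(C(/C=C(\C)CC/C=C(\C)CC/C=C(\C)CC/C=C(\C)CC/C=C(\C)CCC=C(C)C)S(=O)(=O)c2ccccc2)c1OC
F5 | step 15 | tert-butyl{4,5-dimethoxy-2-methyl-3-[(all-E)-hexaprenyl]phenoxy}dimethylsilane | COc1cc(O[Si](C)(C)C(C)(C)C)c(C)c(C/C=C(\C)CC/C=C(\C)CC/C=C(\C)CC/C=C(\C)CC/C=C(\C)CCC=C(C)C)c1OC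
F6 | step 4 | (6E,10E)-3-bromo-12-[(tert-butyldiphenylsilyl)oxy]-2,6,10-trimethyldodeca-6,10-dien-2-ol (racemic) | CC(C)(C)[Si](c1ccccc1)(c1ccccc1)OC/C=C(\C)CC/C=C(\C)CCC(Br)C(C)(C)O
F7 | step 4 | tert-butyl{[(2E,6E)-9-(3,3-dimethyloxiran-2-yl)-3,7-dimethylnona-2,6-dien-1-yl]oxy}diphenylsilane (racemic) | CC(C)(C)[Si](c1ccccc1)(c1ccccc1)OC/C=C(\C)CC/C=C(\C)CCC1OC1(C)C
F8 | step 4 | (4E,8E)-10-[(tert-butyldiphenylsilyl)oxy]-4,8-dimethyldeca-4,8-dienal | CC(C)(C)[Si](c1ccccc1)(c1ccccc1)OC/C=C(\C)CC/C=C(\C)CCC=O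
F9 | step 4 | ethyl (2E,6E,10E)-12-[(tert-butyldiphenylsilyl)oxy]-2,6,10-trimethyldodeca-2,6,10-trienoate | CC(C)(C)[Si](c1ccccc1)(c1ccccc1)OC/C=C(\C)CC/C=C(\C)CC/C=C(\C)C(=O)OCC
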